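The spiro-dihydropyran is opened by a hetero-Diels–Alder disconnection into alantolactone and the enal of the ent-β-elemene series. The route rests on closing ring A of the eudesmane half between C3 and C4 by a Lewis-acid-promoted type 2 carbonyl-ene reaction. The precursor is a single cyclohexane (ring B) that carries a (Z)-ethylidene group on C5, the angular methyl and a 3-oxopropyl chain on quaternary C10 and a ketal at C8. Because C4 is allylic to C5=C6 in the target and C10 bears no hydrogen, this one step forms ring A, sets the axial C4 methyl syn to the C10 methyl and delivers the C5=C6 double bond.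

Key step: step 4

Remark: eudesmane numbering (C1–C15) is used for the lactone half, which has the alantolactone configuration; the cyclohexane of the other half is (1R,2R,4S), the mirror image of the (−)-β-elemene skeleton, so it is made by asymmetric synthesis.

Step 1
Reactants: 1 7-methyl-1,4-dioxaspiro[4.5]decan-8-one (racemic); 2 (R)-1-phenylethan-1-amine; 3 acrylonitrile
Product: 6 3-[(7R)-7-methyl-8-oxo-1,4-dioxaspiro[4.5]decan-7-yl]propanenitrile, via imine 4 (not isolated), via Michael-adduct imine 5 (not isolated)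
Conditions: 2 (1.05 equiv), TsOH·H2O (1 mol %), toluene, reflux, Dean–Stark; then 3 (1.5 equiv), THF, 50 °C; then 10 % aq. AcOH, rt
Reagents that add atoms: water, O
Why: Asymmetric Michael addition of a chiral imine through its more substituted secondary-enamine tautomer (aza-ene-type transition state), in which the acceptor is taken up on the face remote from the phenyl group, so that the (R)-amine should give the (R)-configured quaternary C10 from both enantiomers of 1, and hydrolysis returns the auxiliary.

Step 2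
Reactants: 6
Product: 7 3-[(7R,8Z)-8-ethylidene-7-methyl-1,4-dioxaspiro[4.5]decan-7-yl]propanenitrile
Conditions: EtPPh3Br (3 equiv), KOt-Bu (3 equiv), toluene, 90 °C
Reagents that add atoms: ethyltriphenylphosphonium bromide, CC[P+](c1ccccc1)(c1ccccc1)c1ccccc1.[Br-]
Why: Wittig olefination with a non-stabilised ylide under kinetic control, in which, as in the ethylidenation of other cycloalkanones flanked by a quaternary carbon (17-oxo steroids), the ylide methyl should end cis to the fully substituted C10, giving the (Z)-alkene that the key step needs.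

Step 3
Reactants: 7
Product: 9 3-[(7R,8Z)-8-ethylidene-7-methyl-1,4-dioxaspiro[4.5]decan-7-yl]propanal, via N-aluminio aldimine 8 (not isolated)
Conditions: i-Bu2AlH (1.2 equiv), CH2Cl2, −78 °C; then aq. KNaC4H4O6 (potassium sodium tartrate), rt
Reagents that add atoms: water, O
Why: Partial hydride reduction of the nitrile stops at the N-metallated aldimine, which hydrolyses to the aldehyde on work-up while the ketal and the alkene are untouched.

Step 4
Reactants: 9
Product: 10 (5'R,6'R,8a'R)-5',8a'-dimethyl-3',5',6',7',8',8a'-hexahydro-1'H-spiro[[1,3]dioxolane-2,2'-naphthalen]-6'-ol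
Conditions: Me2AlCl (1.5 equiv), CH2Cl2, −78 to −30 °C; aq. NaHCO3
Reagents that add atoms: none
Why: Me2AlCl activates the aldehyde, C3 bonds to C4 of the (Z)-ethylidene group and the allylic hydrogen on C6 passes to the carbonyl oxygen through a six-membered suprafacial ene transition state, the product being held as its aluminium alkoxide with loss of methane. The closest known reaction type is the Me2AlCl-promoted type 2 intramolecular carbonyl-ene cyclisation of 3-(2-alkylidenecycloalkyl)propanals to bicyclic homoallylic alcohols. Ring A (C10–C1–C2–C3–C4–C5) closes in a chair-like six-membered array with both carbons of the reacting C4=C5 bond inside the new ring (endo to that bond), the tether being attached to the central carbon C5 of the ene unit. C4 is controlled by the alkene geometry: fusion to ring B forces the C10 methyl axial on ring A, the enophile attacks the face opposite to it, and the ethylidene methyl, being cis to C10, becomes the axial substituent syn to the C10 methyl, while C3 is formed with an axial hydroxyl (the oxygen must reach the C6 hydrogen) and is removed later. The step needs bond formation at C4 and not at C5, secured by the developing tertiary cationic character at C5 and by six- over five-membered closure, and hydrogen transfer from C6 only, secured because C10 is quaternary, so the double bond can only end at C5=C6. The low temperature should keep the dioxolane intact.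

Step 5
Reactants: 10
Product: 12 O-[(5'R,6'R,8a'R)-5',8a'-dimethyl-3',5',6',7',8',8a'-hexahydro-1'H-spiro[[1,3]dioxolane-2,2'-naphthalen]-6'-yl] S-methyl carbonodithioate, via sodium xanthate 11 (not isolated)
Conditions: NaH (1.5 equiv), THF, 0 °C; CS2 (3 equiv); then MeI (3 equiv), rt
Reagents that add atoms: carbon disulfide, S=C=S; iodomethane, CI
Why: Xanthate formation from the sodium alkoxide (first stage of a Barton–McCombie deoxygenation), which touches no stereocentre.

Step 6
Reactants: 12
Product: 13 (5'S,8a'R)-5',8a'-dimethyl-3',5',6',7',8',8a'-hexahydro-1'H-spiro[[1,3]dioxolane-2,2'-naphthalene]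
Conditions: Bu3SnH (3 equiv, 0.3 M), AIBN (0.1 equiv), toluene, 110 °C
Reagents that add atoms: none
Why: Barton–McCombie radical deoxygenation, in which the concentrated stannane should reduce the secondary C3 radical faster than it can rearrange through the homoallyl/cyclopropylcarbinyl manifold, leaving C4 and C10 unchanged.

Step 7
Reactants: 13
Product: 14 (5S,8aR)-5,8a-dimethyl-3,5,6,7,8,8a-hexahydronaphthalen-2(1H)-one
Conditions: PPTS (0.2 equiv), acetone/H2O 9:1, 40 °C
Reagents that add atoms: water, O
Why: Mild acid-catalysed hydrolysis of the dioxolane, weak enough that the C5=C6 double bond should stay out of conjugation with the new C8 ketone.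

Step 8
Reactants: 14; 15 tert-butyl bromoacetate
Product: 17 tert-butyl 2-[(3S,5S,8aR)-5,8a-dimethyl-2-oxo-1,2,3,5,6,7,8,8a-octahydronaphthalen-3-yl]acetate, via 7α-epimer 16 (not isolated)
Conditions: LiN(i-Pr)2 (1.05 equiv), THF, −78 °C; 15 (1.0 equiv), −78 to −40 °C; then KOt-Bu (1.5 equiv), t-BuOH/THF, −40 to −20 °C; then poured into AcOH/THF, −78 °C
Reagents that add atoms: none
Why: Kinetic deprotonation at the doubly activated C7 and α-alkylation of the linear dienolate (enolate alkylation) should occur mainly pseudo-axially on the α face, and re-formation of the dienolate followed by its kinetic C7-protonation from the same α face (deconjugative protonation) then leaves the side chain β and pseudo-equatorial with the double bond still at C5=C6.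

Step 9
Reactants: 17
Product: 19 (3aS,5S,8aR,9aR)-5,8a-dimethyl-3a,5,6,7,8,8a,9,9a-octahydronaphtho[2,3-b]furan-2(3H)-one, via hydroxy ester 18 (not isolated)
Conditions: LiBH(s-Bu)3 (1.2 equiv), THF, −78 °C; aq. NH4Cl; then TsOH·H2O (5 mol %), CH2Cl2, rt
Reagents that add atoms: none
Why: Hydride reduction of the C8 ketone from the α face, the β face being blocked by the syn-axial C10 methyl, gives the axial 8β-alcohol cis to the C7 side chain, and acid-catalysed lactonisation closes the cis-fused γ-lactone.

Step 10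
Reactants: 19
Product: 22 alantolactone [(3aR,5S,8aR,9aR)-5,8a-dimethyl-3-methylidene-3a,5,6,7,8,8a,9,9a-octahydronaphtho[2,3-b]furan-2(3H)-one], via Mannich base 20 (not isolated), via ammonium iodide 21 (not isolated)
Conditions: LiN(i-Pr)2 (1.2 equiv), THF, −78 °C; CH2=NMe2+ I− (2 equiv), −78 °C to rt; then MeI, MeOH, rt; then aq. NaHCO3, CH2Cl2, rt
Reagents that add atoms: N,N-dimethylmethyleneiminium iodide, C=[N+](C)C.[I-]
Why: Mannich reaction of the lactone enolate, N-quaternisation and E1cB elimination (α-methylenation of a lactone), after which C11 is trigonal so that its transient configuration does not matter.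

Step 11
Reactants: 23 cyclohex-2-en-1-one; 24 4,4,5,5-tetramethyl-2-(prop-1-en-2-yl)-1,3,2-dioxaborolane
Product: 25 (3S)-3-(prop-1-en-2-yl)cyclohexan-1-one
Conditions: [RhCl(cod)]2 (1.5 mol %), (S)-BINAP (3.3 mol %), KOH (0.5 equiv), 1,4-dioxane/H2O 10:1, 40 °C
Reagents that add atoms: none
Why: Rhodium-catalysed asymmetric conjugate addition of an alkenylboron reagent (Hayashi–Miyaura reaction), in which the (S)-BINAP complex should deliver the alkenyl group to the enone face that gives the (S)-ketone, fixing the later C4 of the cyclohexane.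

Step 12
Reactants: 25
Product: 26 (2Z,5S)-2-(hydroxymethylidene)-5-(prop-1-en-2-yl)cyclohexan-1-one
Conditions: NaH (1.5 equiv), HCO2Et (3 equiv), EtOH (cat.), Et2O, 0 °C to rt; then 1 M HCl
Reagents that add atoms: ethyl formate, CCOC=O
Why: Crossed Claisen condensation (α-formylation), which for 3-substituted cyclohexanones takes place at the less hindered C6, away from the substituent.

Step 13
Reactants: 26
Product: 27 (1R,4S)-1-methyl-2-oxo-4-(prop-1-en-2-yl)cyclohexane-1-carbaldehyde
Conditions: MeI (3 equiv), K2CO3 (2 equiv), acetone, 50 °C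
Reagents that add atoms: iodomethane, CI
Why: C-alkylation of the β-keto aldehyde enolate, where axial attack through a chair-like transition state with the isopropenyl group equatorial should place the new methyl cis to that group (formyl trans), the minor diastereomer and any O-methyl product being removed by chromatography.

Step 14
Reactants: 27
Product: 28 (2R,5S)-2-ethenyl-2-methyl-5-(prop-1-en-2-yl)cyclohexan-1-one
Conditions: MePPh3Br (1.05 equiv), KN(SiMe3)2 (1.0 equiv), THF, −78 to 0 °C
Reagents that add atoms: methyltriphenylphosphonium bromide, C[P+](c1ccccc1)(c1ccccc1)c1ccccc1.[Br-]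
Why: Chemoselective Wittig methylenation of the aldehyde beside the hindered ketone, leaving the quaternary centre untouched.

Step 15
Reactants: 28
Product: 29 (2R,5S)-2-ethenyl-2-methyl-5-(prop-1-en-2-yl)cyclohexane-1-carbonitrile (C1 epimers)
Conditions: TosMIC (1.5 equiv), KOt-Bu (2.5 equiv), EtOH (1.5 equiv), DME, 0 to 40 °C
Reagents that add atoms: p-toluenesulfonylmethyl isocyanide, Cc1ccc(cc1)S(=O)(=O)C[N+]#[C-]
Why: Van Leusen reductive cyanation converts the ketone into the one-carbon-homologated nitrile, and the configuration of the new carbon is corrected in the next step.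

Step 16
Reactants: 29
Product: 32 1-[(1S,2R,5S)-2-ethenyl-2-methyl-5-(prop-1-en-2-yl)cyclohexyl]ethan-1-one, via lithium ketimide 30 (not isolated), via epimeric ketone mixture 31 (not isolated)
Conditions: MeLi (3 equiv), Et2O, 0 °C to reflux; then 2 M HCl, THF, rt; then NaOMe (0.2 equiv), MeOH, rt
Reagents that add atoms: methyllithium, [Li]C; water, O
Why: Organolithium addition to the nitrile and hydrolysis of the ketimine give the methyl ketone, and base equilibration through the enolate should set the acetyl group equatorial, trans to the vinyl group and cis to the remote isopropenyl group (thermodynamic control).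

Step 17
Reactants: 32
Product: 33 ent-β-elemene [(1R,2R,4S)-1-ethenyl-1-methyl-2,4-di(prop-1-en-2-yl)cyclohexane]
Conditions: MePPh3Br (3 equiv), KOt-Bu (3 equiv), toluene, 80 °C
Reagents that add atoms: methyltriphenylphosphonium bromide, C[P+](c1ccccc1)(c1ccccc1)c1ccccc1.[Br-]
Why: Wittig methylenation of the hindered methyl ketone, in which any epimerisation under the basic conditions returns the same, more stable equatorial isomer.

Step 18
Reactants: 33
Product: 35 ent-β-elemenal [2-[(1S,3R,4R)-4-ethenyl-4-methyl-3-(prop-1-en-2-yl)cyclohexyl]prop-2-enal], via allylic alcohol 34 (not isolated)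
Conditions: SeO2 (0.3 equiv), t-BuOOH (2 equiv), CH2Cl2, 0 °C to rt; then MnO2 (10 equiv), CH2Cl2, rt
Reagents that add atoms: tert-butyl hydroperoxide, CC(C)(C)OO
Why: SeO2 allylic oxidation (ene reaction then [2,3]-sigmatropic shift) should prefer the methyl of the isopropenyl group on C4, which is less shielded than the one next to the quaternary carbon, and MnO2 takes the allylic alcohol to the enal, the reaction being stopped at partial conversion and regioisomers removed by chromatography.

Step 19
Reactants: 22; 35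
Product: 36 target CNP0175206.1
Conditions: 22 (3 equiv), 35 added over 12 h, BHT (2 mol %), toluene (2 M), 110 °C, sealed tube
Reagents that add atoms: none
Why: Thermal hetero-Diels–Alder reaction of the 1-oxadiene of 35 with the exocyclic methylene of 22, with the regiochemistry of enal dimerisation (oxygen to the carbonyl-bearing C11), in which attack on the convex α face of the cis-fused lactone (the side of H7 and H8) should set the spiro centre with the pyran oxygen α, and the excess dienophile suppresses self-dimerisation of the enal.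

Compound list
1 | 7-methyl-1,4-dioxaspiro[4.5]decan-8-one (racemic) | CC1CC2(CCC1=O)OCCO2 | starting material
2 | (R)-1-phenylethan-1-amine | C[C@@H](N)c1ccccc1 | starting material
3 | acrylonitrile | C=CC#N | starting material
4 | 7-methyl-N-[(1R)-1-phenylethyl]-1,4-dioxaspiro[4.5]decan-8-imine (C7 epimers) | C[C@@H](N=C1CCC2(CC1C)OCCO2)c1ccccc1 | intermediate (not isolated)
5 | 3-[(7R)-7-methyl-8-{[(1R)-1-phenylethyl]imino}-1,4-dioxaspiro[4.5]decan-7-yl]propanenitrile | C[C@@H](N=C1CCC2(C[C@@]1(C)CCC#N)OCCO2)c1ccccc1 | intermediate (not isolated)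
6 | 3-[(7R)-7-methyl-8-oxo-1,4-dioxaspiro[4.5]decan-7-yl]propanenitrile | N#CCC[C@]1(C)CC2(CCC1=O)OCCO2 | intermediate
7 | 3-[(7R,8Z)-8-ethylidene-7-methyl-1,4-dioxaspiro[4.5]decan-7-yl]propanenitrile | N#CCC[C@]1(C)CC2(CC/C1=C/C)OCCO2 | intermediate
8 | N-(diisobutylaluminio) aldimine of 9 | CC(C)C[Al](CC(C)C)N=CCC[C@]1(C)CC2(CC/C1=C/C)OCCO2 | intermediate (not isolated)
9 | 3-[(7R,8Z)-8-ethylidene-7-methyl-1,4-dioxaspiro[4.5]decan-7-yl]propanal | O=CCC[C@]1(C)CC2(CC/C1=C/C)OCCO2 | intermediate
10 | (5'R,6'R,8a'R)-5',8a'-dimethyl-3',5',6',7',8',8a'-hexahydro-1'H-spiro[[1,3]dioxolane-2,2'-naphthalen]-6'-ol (3α-OH, 4β-Me, Δ5, C8 ketal) | C[C@H]1[C@H](O)CC[C@]2(C1=CCC3(C2)OCCO3)C | intermediate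
11 | sodium O-alkyl dithiocarbonate of 10 | C[C@H]1[C@H](OC(=S)[S-])CC[C@]2(C1=CCC3(C2)OCCO3)C.[Na+] | intermediate (not isolated)
12 | S-methyl xanthate of 10 | C[C@H]1[C@H](OC(=S)SC)CC[C@]2(C1=CCC3(C2)OCCO3)C | intermediate
13 | (5'S,8a'R)-5',8a'-dimethyl-3',5',6',7',8',8a'-hexahydro-1'H-spiro[[1,3]dioxolane-2,2'-naphthalene] | C[C@H]1CCC[C@]2(C1=CCC3(C2)OCCO3)C | intermediate
14 | (5S,8aR)-5,8a-dimethyl-3,5,6,7,8,8a-hexahydronaphthalen-2(1H)-one | C[C@H]1CCC[C@]2(C1=CCC(=O)C2)C | intermediate
15 | tert-butyl bromoacetate | BrCC(=O)OC(C)(C)C | starting material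
16 | tert-butyl 2-[(3R,5S,8aR)-5,8a-dimethyl-2-oxo-1,2,3,5,6,7,8,8a-octahydronaphthalen-3-yl]acetate (7α side chain) | C[C@H]1CCC[C@]2(C1=C[C@@H](CC(=O)OC(C)(C)C)C(=O)C2)C | intermediate (not isolated)
17 | tert-butyl 2-[(3S,5S,8aR)-5,8a-dimethyl-2-oxo-1,2,3,5,6,7,8,8a-octahydronaphthalen-3-yl]acetate (7β side chain) | C[C@H]1CCC[C@]2(C1=C[C@H](CC(=O)OC(C)(C)C)C(=O)C2)C | intermediate
18 | tert-butyl 2-[(2R,3S,5S,8aR)-2-hydroxy-5,8a-dimethyl-1,2,3,5,6,7,8,8a-octahydronaphthalen-3-yl]acetate (8β-OH) | C[C@H]1CCC[C@]2(C1=C[C@H](CC(=O)OC(C)(C)C)[C@H](O)C2)C | intermediate (not isolated)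
19 | (3aS,5S,8aR,9aR)-5,8a-dimethyl-3a,5,6,7,8,8a,9,9a-octahydronaphtho[2,3-b]furan-2(3H)-one | C[C@H]1CCC[C@]2(C1=C[C@H]3[C@@H](C2)OC(=O)C3)C | intermediate
20 | 3-[(dimethylamino)methyl] derivative of 19 (C11 epimers) | C[C@H]1CCC[C@]2(C1=C[C@H]3[C@@H](C2)OC(=O)C3CN(C)C)C | intermediate (not isolated)
21 | trimethylammonium iodide of 20 | C[C@H]1CCC[C@]2(C1=C[C@H]3[C@@H](C2)OC(=O)C3C[N+](C)(C)C)C.[I-] | intermediate (not isolated)
22 | alantolactone, (3aR,5S,8aR,9aR)-5,8a-dimethyl-3-methylidene-3a,5,6,7,8,8a,9,9a-octahydronaphtho[2,3-b]furan-2(3H)-one | C[C@H]1CCC[C@]2(C1=C[C@H]3[C@@H](C2)OC(=O)C3=C)C | intermediate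
23 | cyclohex-2-en-1-one | O=C1C=CCCC1 | starting material
24 | 4,4,5,5-tetramethyl-2-(prop-1-en-2-yl)-1,3,2-dioxaborolane | CC(=C)B1OC(C)(C)C(C)(C)O1 | starting material
25 | (3S)-3-(prop-1-en-2-yl)cyclohexan-1-one | O=C1C[C@@H](C(C)=C)CCC1 | intermediate
26 | (2Z,5S)-2-(hydroxymethylidene)-5-(prop-1-en-2-yl)cyclohexan-1-one | O=C1C[C@@H](C(C)=C)CC/C1=C/O | intermediate
27 | (1R,4S)-1-methyl-2-oxo-4-(prop-1-en-2-yl)cyclohexane-1-carbaldehyde | O=C[C@@]1(C)CC[C@H](C(C)=C)CC1=O | intermediate
28 | (2R,5S)-2-ethenyl-2-methyl-5-(prop-1-en-2-yl)cyclohexan-1-one | C=C[C@@]1(C)CC[C@H](C(C)=C)CC1=O | intermediate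
29 | (2R,5S)-2-ethenyl-2-methyl-5-(prop-1-en-2-yl)cyclohexane-1-carbonitrile (C1 epimers) | C=C[C@@]1(C)CC[C@H](C(C)=C)CC1C#N | intermediate
30 | lithium ketimide from 29 and MeLi (C1 epimers) | C=C[C@@]1(C)CC[C@H](C(C)=C)CC1C(C)=N[Li] | intermediate (not isolated)
31 | 1-[(2R,5S)-2-ethenyl-2-methyl-5-(prop-1-en-2-yl)cyclohexyl]ethan-1-one (C1 epimers) | C=C[C@@]1(C)CC[C@H](C(C)=C)CC1C(C)=O | intermediate (not isolated)
32 | 1-[(1S,2R,5S)-2-ethenyl-2-methyl-5-(prop-1-en-2-yl)cyclohexyl]ethan-1-one | C=C[C@@]1(C)CC[C@H](C(C)=C)C[C@@H]1C(C)=O | intermediate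
33 | ent-β-elemene, (1R,2R,4S)-1-ethenyl-1-methyl-2,4-di(prop-1-en-2-yl)cyclohexane | C=C[C@@]1(C)CC[C@H](C(C)=C)C[C@@H]1C(C)=C | intermediate
34 | 2-[(1S,3R,4R)-4-ethenyl-4-methyl-3-(prop-1-en-2-yl)cyclohexyl]prop-2-en-1-ol | C=C[C@@]1(C)CC[C@H](C(=C)CO)C[C@@H]1C(C)=C | intermediate (not isolated)
35 | ent-β-elemenal, 2-[(1S,3R,4R)-4-ethenyl-4-methyl-3-(prop-1-en-2-yl)cyclohexyl]prop-2-enal | C=C[C@@]1(C)CC[C@H](C(=C)C=O)C[C@@H]1C(C)=C | intermediate
36 | target CNP0175206.1: spiro-dihydropyran adduct of 22 (through C11 and C13, pyran oxygen α on C11) and 35 | C=C[C@@]1(C)CC[C@H](C2=CO[C@@]3(CC2)C(=O)O[C@@H]2C[C@@]4(C)CCC[C@H](C)C4=C[C@@H]23)C[C@@H]1C(=C)C | target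

Total step count: 19. Longest linear sequence: 11 steps (steps 1 to 10 and step 19).

Steps most likely to fail

Step 4 (key step). The chloroaluminium reagent may open or ionise the dioxolane, or the closure may pass through a boat-like array and erode the C4 selectivity. The fallback sets out from aldehyde 9 and comes back to the route at ketone 14, so that steps 4 to 7 are bypassed. NaBH4 in MeOH reduces 9 to 3-[(7R,8Z)-8-ethylidene-7-methyl-1,4-dioxaspiro[4.5]decan-7-yl]propan-1-ol F1, and I2, PPh3 and imidazole convert it into (7R,8Z)-8-ethylidene-7-(3-iodopropyl)-7-methyl-1,4-dioxaspiro[4.5]decane F2. PPTS in wet acetone removes the ketal to give (3R,4Z)-4-ethylidene-3-(3-iodopropyl)-3-methylcyclohexan-1-one F3. 2-Iodoxybenzoic acid in DMSO at 70 °C dehydrogenates C6–C7, the only direction open because C10 is quaternary, to the dienone (4Z,5R)-4-ethylidene-5-(3-iodopropyl)-5-methylcyclohex-2-en-1-one F4. Bu3SnH and AIBN in benzene at 80 °C then generate the C3 radical, which adds in the 6-endo mode to C4, the δ-terminus of the dienone, and hydrogen transfer to C7 of the dienoxyl radical gives 14.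

Step 19. The cross-cycloaddition of two electron-poor partners may be slow, so that self-dimerisation or polymerisation of the enal takes over. The fallback sets out from 22 and 35 and comes back at the target 36, building the dihydropyran stepwise. PhSeH (from PhSeSePh and NaBH4 in EtOH) adds to 35 in conjugate fashion to give 2-[(1S,3R,4R)-4-ethenyl-4-methyl-3-(prop-1-en-2-yl)cyclohexyl]-3-(phenylselanyl)propanal F5, and HC(OMe)3 with PPTS in MeOH gives its dimethyl acetal F6. Bu3SnH and AIBN in the presence of 22 add the primary radical from F6 to C13 of the methylene lactone (Giese addition) to give the 11,13-dihydro adduct F7. KN(SiMe3)2 and 2-(phenylsulfonyl)-3-phenyloxaziridine hydroxylate the C11 enolate on the convex α face to give the 11α-hydroxy lactone F8. PPTS in wet acetone frees the aldehyde, which closes to the lactol F9, and MsCl with Et3N dehydrates F9 to the enol ether 36.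

Step 2. Olefination of the hindered ketone may stall, or the alkene may form with insufficient (Z)-selectivity, which would invert C4 in step 4. The fallback sets out from 6 and comes back at 7 by a Horner–Wittig sequence. Lithiated ethyldiphenylphosphine oxide (Ph2P(O)Et, n-BuLi, THF, −78 °C) adds to 6 to give the β-hydroxy phosphine oxide 3-{(7R)-8-[1-(diphenylphosphoryl)ethyl]-8-hydroxy-7-methyl-1,4-dioxaspiro[4.5]decan-7-yl}propanenitrile F10. Its diastereomers are separated, and those with the relative configuration that leads to the (Z)-alkene are treated with NaH in DMF, where stereospecific syn-elimination gives 7.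

Further compounds
F1 | step 4 | 3-[(7R,8Z)-8-ethylidene-7-methyl-1,4-dioxaspiro[4.5]decan-7-yl]propan-1-ol | OCCC[C@]1(C)CC2(CC/C1=C/C)OCCO2
F2 | step 4 | (7R,8Z)-8-ethylidene-7-(3-iodopropyl)-7-methyl-1,4-dioxaspiro[4.5]decane | ICCC[C@]1(C)CC2(CC/C1=C/C)OCCO2
F3 | step 4 | (3R,4Z)-4-ethylidene-3-(3-iodopropyl)-3-methylcyclohexan-1-one | ICCC[C@]1(C)CC(=O)CC/C1=C/C
F4 | step 4 | (4Z,5R)-4-ethylidene-5-(3-iodopropyl)-5-methylcyclohex-2-en-1-one | ICCC[C@]1(C)CC(=O)C=C/C1=C/C
F5 | step 19 | 2-[(1S,3R,4R)-4-ethenyl-4-methyl-3-(prop-1-en-2-yl)cyclohexyl]-3-(phenylselanyl)propanal (C2 epimers) | C=C[C@@]1(C)CC[C@H](C(C[Se]c2ccccc2)C=O)C[C@@H]1C(=C)C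
F6 | step 19 | dimethyl acetal of F5 | C=C[C@@]1(C)CC[C@H](C(C[Se]c2ccccc2)C(OC)OC)C[C@@H]1C(=C)C
F7 | step 19 | 11,13-dihydroalantolactone carrying the 3-(elemanyl)-4,4-dimethoxybutyl chain on C11 (Giese adduct, C11 epimers) | C=C[C@@]1(C)CC[C@H](C(C(OC)OC)CCC3C(=O)O[C@@H]2C[C@@]4(C)CCC[C@H](C)C4=C[C@@H]23)C[C@@H]1C(=C)C
F8 | step 19 | 11α-hydroxy derivative of F7 | C=C[C@@]1(C)CC[C@H](C(C(OC)OC)CC[C@]3(O)C(=O)O[C@@H]2C[C@@]4(C)CCC[C@H](C)C4=C[C@@H]23)C[C@@H]1C(=C)C
F9 | step 19 | spiro lactol (6'-hydroxy-tetrahydropyran) formed from F8 | C=C[C@@]1(C)CC[C@H](C2CC[C@]3(OC2O)C(=O)O[C@@H]2C[C@@]4(C)CCC[C@H](C)C4=C[C@@H]23)C[C@@H]1C(=C)C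
F10 | step 2 | 3-{(7R)-8-[1-(diphenylphosphoryl)ethyl]-8-hydroxy-7-methyl-1,4-dioxaspiro[4.5]decan-7-yl}propanenitrile | N#CCC[C@]1(C)CC2(CCC1(O)C(C)P(=O)(c1ccccc1)c1ccccc1)OCCO2
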